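**Plan**

1. The target is read as epiguibourtinidol-(4β→8)-epicatechin: an upper 5-deoxyflavan-3-ol unit (2R,3R,4R; 2,3-cis-3,4-trans) joined through C-4 to C-8 of a (2R,3R)-epicatechin unit.
2. Retrosynthetic cuts, in order: C-4–C-4a of the upper pyran ring (last ring closure), the interflavan C-4–C-8 bond (aryllithium + aldehyde), O-1–C-8a (aryl ether to a meta-benzyloxyphenyl ring), and C-2–C-3 (acylation of a glycolate enolate).
3. Enabling feature: C-4 sits on C-8 of the phloroglucinol-type ring A of the lower unit, ortho to O-1 and O-7 and para to O-5, so a C-4 carbinol ionises under trace acid. C-4a of the upper resorcinol-type ring A is para to O-7, ortho to O-1 and six atoms from C-4, and the upper C-5 carries only hydrogen.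
4. Forward: the open chain C-2–C-3–C-4 is built first (keto ester, syn hydroxy ester, aryl ether, aldehyde) and joined to 8-lithiated perbenzylated epicatechin; only then is the upper pyran ring closed. The lower rings come intact from (−)-epicatechin, and all eight benzyl ethers fall in the last step.
5. Stereochemistry: lower C-2/C-3 from (−)-epicatechin; upper C-2/C-3 from catalyst-controlled transfer hydrogenation with dynamic kinetic resolution, carried through an O-arylation that does not break the carbinol C–O bond; upper C-4 from the ring closure, anti to O-3.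

Key step: step 9

Assumption: compounds 1, 2, 5 and 8 are purchasable, and carbinol 13 is carried on as the mixture of epimers at its carbinol carbon, since both converge in step 9.

**Route**

Step 1
Reactants: 1 methyl 2-(benzyloxy)acetate; 2 4-(benzyloxy)benzoyl chloride
Product: 3 methyl 2-(benzyloxy)-3-[4-(benzyloxy)phenyl]-3-oxopropanoate (racemic)
Conditions: LiN(SiMe3)2 (2.1 equiv), THF, −78 °C; then 2, −78 → 0 °C; 1 M HCl
Reagents that add atoms: none
Why: Crossed Claisen-type C-acylation of the lithium enolate of the glycolate ester by a non-enolisable aroyl chloride, in which the second equivalent of base stores the product as its enolate and so prevents a second acylation; the α-centre is left racemic because it is set in step 2.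

Step 2
Reactants: 3 methyl 2-(benzyloxy)-3-[4-(benzyloxy)phenyl]-3-oxopropanoate
Product: 4 methyl (2S,3R)-2-(benzyloxy)-3-[4-(benzyloxy)phenyl]-3-hydroxypropanoate (syn)
Conditions: RuCl(p-cymene)[(S,S)-TsDPEN] (1 mol %), HCO2H/Et3N (5:2), CH2Cl2, 30 °C
Reagents that add atoms: none
Why: Noyori–Ikariya asymmetric transfer hydrogenation under dynamic kinetic resolution, in which the α-centre racemises through the enol faster than reduction, the (S,S)-catalyst delivers hydride to the aryl ketone face fixed by the arene CH/π contact (the sense that gives (S)-1-phenylethanol, here labelled 3R because the α-carbon outranks the aryl group), and the enantiomer of 3 leading to the syn (2S,3R) hydroxy ester should be reduced preferentially, as is typical of α-alkoxy-β-keto esters.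

Step 3
Reactants: 4 methyl (2S,3R)-2-(benzyloxy)-3-[4-(benzyloxy)phenyl]-3-hydroxypropanoate; 5 potassium [3-(benzyloxy)phenyl]trifluoroborate
Product: 6 methyl (2S,3R)-2-(benzyloxy)-3-[3-(benzyloxy)phenoxy]-3-[4-(benzyloxy)phenyl]propanoate
Conditions: 5 (2 equiv), Cu(OAc)2·H2O (10 mol %), DMAP (20 mol %), 4 Å MS, O2 (1 atm), CH2Cl2, rt
Reagents that add atoms: none
Why: Chan–Lam-type oxidative copper etherification of a secondary alcohol, in which the aryl group passes from boron to the copper alkoxide and reductive elimination from trivalent copper forms the aryl–O bond at the ipso carbon only (benzyloxy group meta to the new ether oxygen), so the carbinol C–O bond is never broken, the 3R centre is retained, and the neutral conditions spare the retro-aldol-prone β-hydroxy ester.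

Step 4
Reactants: 6 methyl (2S,3R)-2-(benzyloxy)-3-[3-(benzyloxy)phenoxy]-3-[4-(benzyloxy)phenyl]propanoate
Product: 7 (2S,3R)-2-(benzyloxy)-3-[3-(benzyloxy)phenoxy]-3-[4-(benzyloxy)phenyl]propanal
Conditions: i-Bu2AlH (1.1 equiv), CH2Cl2, −78 °C; MeOH, then aq. potassium sodium tartrate
Reagents that add atoms: none
Why: Partial reduction of an ester with i-Bu2AlH, in which the tetrahedral aluminium hemiacetal chelated by the α-benzyloxy oxygen persists at −78 °C and collapses to the aldehyde only on work-up, while the absence of base keeps the epimerisable α-centre and the β-aryloxy group in place.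

Step 5
Reactants: 8 (−)-epicatechin
Product: 9 5,7,3',4'-tetra-O-benzyl-(−)-epicatechin
Conditions: BnBr (4.4 equiv), K2CO3, DMF, argon, 0 °C → rt
Reagents that add atoms: benzyl bromide, BrCc1ccccc1
Why: Williamson etherification in which K2CO3 deprotonates only the four phenols, so the secondary 3-hydroxyl stays free, and the mild base at room temperature under argon avoids C-2 epimerisation and oxidation.

Step 6
Reactants: 9 5,7,3',4'-tetra-O-benzyl-(−)-epicatechin
Product: 10 3,5,7,3',4'-penta-O-benzyl-(−)-epicatechin
Conditions: NaH, BnBr, Bu4NI (cat.), THF/DMF, 0 °C → rt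
Reagents that add atoms: benzyl bromide, BrCc1ccccc1
Why: Williamson etherification of the remaining secondary alcohol as its sodium alkoxide, which touches no stereocentre.

Step 7
Reactants: 10 3,5,7,3',4'-penta-O-benzyl-(−)-epicatechin
Product: 11 8-bromo-3,5,7,3',4'-penta-O-benzyl-(−)-epicatechin
Conditions: NBS (1.0 equiv), CH2Cl2, −78 °C → rt
Reagents that add atoms: N-bromosuccinimide, O=C1CCC(=O)N1Br
Why: Electrophilic aromatic bromination of the phloroglucinol-type ring A, by far the most electron-rich ring, expected at C-8 in line with the known preference of benzylated flavan-3-ols for C-8 over C-6 with one equivalent of reagent at low temperature.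

Step 8
Reactants: 11 8-bromo-3,5,7,3',4'-penta-O-benzyl-(−)-epicatechin; 7 (2S,3R)-2-(benzyloxy)-3-[3-(benzyloxy)phenoxy]-3-[4-(benzyloxy)phenyl]propanal
Product: 13 (1ξ,2R,3R)-2-(benzyloxy)-3-[3-(benzyloxy)phenoxy]-3-[4-(benzyloxy)phenyl]-1-[(2R,3R)-3,5,7-tris(benzyloxy)-2-[3,4-bis(benzyloxy)phenyl]chroman-8-yl]propan-1-ol, via 8-lithio-penta-O-benzylepicatechin 12 (not isolated)
Conditions: 11 (1.3 equiv), t-BuLi (2.0 equiv per 11), THF, −78 °C; then 7, −78 → −40 °C; H2O quench; crude product through Et3N-deactivated silica
Reagents that add atoms: none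
Why: Bromine–lithium exchange (the second equivalent of t-BuLi destroys the t-BuBr formed) followed by 1,2-addition of the aryllithium to the aldehyde fixes the interflavan bond unambiguously at C-8, and the new carbinol centre is formed without control, which is immaterial because step 9 ionises it.

Step 9
Reactants: 13 the carbinol from step 8 (both epimers)
Product: 14 octa-O-benzyl-epiguibourtinidol-(4β→8)-epicatechin, (2R,3R,4R)-3,7-bis(benzyloxy)-2-[4-(benzyloxy)phenyl]-4-[(2R,3R)-3,5,7-tris(benzyloxy)-2-[3,4-bis(benzyloxy)phenyl]chroman-8-yl]chromane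
Conditions: Me3SiOTf (10 mol %), 4 Å MS, CH2Cl2 (0.01 M), −78 → −40 °C; then Et3N
Reagents that add atoms: none
Why: The silyl triflate (or the trace TfOH it releases) ionises either epimer of the carbinol because C-4 is attached to C-8 of the lower ring A, ortho to O-1 and O-7 and para to O-5, so a quinone-methide-like benzylic cation forms at −78 °C, well below the point at which the C-2 benzylic aryl ether would ionise. The tethered meta-benzyloxyphenyl ether then attacks through the carbon para to its benzyloxy group and ortho to the ether oxygen (future C-4a) and loses a proton, an intramolecular Friedel–Crafts alkylation whose closest known relatives are the acid-mediated cyclisations of 3-aryloxy-1-arylpropan-1-ols to 4-arylchromans and, with reversed polarity, the couplings of flavan C-4 cations with flavan-3-ols. The upper pyran ring closes in the 6-exo-trig mode with respect to the C-4=C-8 bond of the cation (the arene C-4a=C-8a bond becomes part of the ring). C-4 is the only new stereocentre and is controlled by the fixed C-3 centre: allylic 1,3-strain against the two ortho oxygens of the lower ring A keeps O-3 out of the cation plane on the side away from the arene, which can only reach C-4 from the C-2 side, so the new C-4–C-4a bond forms anti to the 3-benzyloxy group and both epimers of 13 should converge on the 3,4-trans (4R) product through a chair-like transition state. The selectivities needed are the para over the ortho position of the aryl ether (the carbon between its two oxygens is hindered and would give a 5-oxygenated isomer), this ring over the 2-aryl ring and the benzyl groups (their reachable carbons are not activated by oxygen or would close a five-membered ring), and cyclisation over intermolecular alkylation, secured by the substitution pattern and high dilution.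

Step 10
Reactants: 14 octa-O-benzyl-epiguibourtinidol-(4β→8)-epicatechin
Product: 15 epiguibourtinidol-(4β→8)-epicatechin, (2R,3R,4R)-2-(4-hydroxyphenyl)-4-[(2R,3R)-2-(3,4-dihydroxyphenyl)-3,5,7-trihydroxychroman-8-yl]chromane-3,7-diol
Conditions: H2 (1 atm), Pd(OH)2/C, THF/MeOH/H2O, rt
Reagents that add atoms: none
Why: Catalytic hydrogenolysis of the eight benzyl ethers over Pd(OH)2/C under neutral conditions, which should leave the diarylmethine C-4–C-8 bond, the cyclic benzylic C-2–O-1 bonds and all five stereocentres untouched.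

**Compound list**

1 | methyl 2-(benzyloxy)acetate | COC(=O)COCc1ccccc1 | starting material
2 | 4-(benzyloxy)benzoyl chloride | O=C(Cl)c1ccc(OCc2ccccc2)cc1 | starting material
3 | methyl 2-(benzyloxy)-3-[4-(benzyloxy)phenyl]-3-oxopropanoate (racemic) | COC(=O)C(OCc1ccccc1)C(=O)c1ccc(OCc2ccccc2)cc1 | intermediate
4 | methyl (2S,3R)-2-(benzyloxy)-3-[4-(benzyloxy)phenyl]-3-hydroxypropanoate | c1ccccc1COc1ccc(cc1)[C@@H](O)[C@H](OCc1ccccc1)C(=O)OC | intermediate
5 | potassium [3-(benzyloxy)phenyl]trifluoroborate | [K+].F[B-](F)(F)c1cccc(OCc2ccccc2)c1 | starting material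
6 | methyl (2S,3R)-2-(benzyloxy)-3-[3-(benzyloxy)phenoxy]-3-[4-(benzyloxy)phenyl]propanoate | c1ccccc1COc1ccc(cc1)[C@@H](Oc1cccc(OCc2ccccc2)c1)[C@H](OCc1ccccc1)C(=O)OC | intermediate
7 | (2S,3R)-2-(benzyloxy)-3-[3-(benzyloxy)phenoxy]-3-[4-(benzyloxy)phenyl]propanal | c1ccccc1COc1ccc(cc1)[C@@H](Oc1cccc(OCc2ccccc2)c1)[C@H](OCc1ccccc1)C=O | intermediate
8 | (−)-epicatechin, (2R,3R)-2-(3,4-dihydroxyphenyl)chromane-3,5,7-triol | Oc1cc(O)c2c(c1)O[C@H](c1ccc(O)c(O)c1)[C@H](O)C2 | starting material
9 | 5,7,3',4'-tetra-O-benzyl-(−)-epicatechin, (2R,3R)-5,7-bis(benzyloxy)-2-[3,4-bis(benzyloxy)phenyl]chroman-3-ol | c1ccccc1COc1cc(OCc3ccccc3)c2c(c1)O[C@H](c1ccc(OCc3ccccc3)c(OCc3ccccc3)c1)[C@H](O)C2 | intermediate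
10 | 3,5,7,3',4'-penta-O-benzyl-(−)-epicatechin, (2R,3R)-3,5,7-tris(benzyloxy)-2-[3,4-bis(benzyloxy)phenyl]chromane | c1ccccc1COc1cc(OCc3ccccc3)c2c(c1)O[C@H](c1ccc(OCc3ccccc3)c(OCc3ccccc3)c1)[C@H](OCc3ccccc3)C2 | intermediate
11 | 8-bromo-3,5,7,3',4'-penta-O-benzyl-(−)-epicatechin, (2R,3R)-3,5,7-tris(benzyloxy)-2-[3,4-bis(benzyloxy)phenyl]-8-bromochromane | Brc1c(OCc3ccccc3)cc(OCc3ccccc3)c2c1O[C@H](c1ccc(OCc3ccccc3)c(OCc3ccccc3)c1)[C@H](OCc3ccccc3)C2 | intermediate
12 | 8-lithio-3,5,7,3',4'-penta-O-benzyl-(−)-epicatechin (aryllithium, not isolated) | [Li]c1c(OCc3ccccc3)cc(OCc3ccccc3)c2c1O[C@H](c1ccc(OCc3ccccc3)c(OCc3ccccc3)c1)[C@H](OCc3ccccc3)C2 | intermediate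
13 | (1ξ,2R,3R)-2-(benzyloxy)-3-[3-(benzyloxy)phenoxy]-3-[4-(benzyloxy)phenyl]-1-[(2R,3R)-3,5,7-tris(benzyloxy)-2-[3,4-bis(benzyloxy)phenyl]chroman-8-yl]propan-1-ol (both epimers at C-1) | c1ccccc1COc1ccc(cc1)[C@@H](Oc1cccc(OCc2ccccc2)c1)[C@H](OCc1ccccc1)C(O)c1c(OCc3ccccc3)cc(OCc3ccccc3)c2c1O[C@H](c1ccc(OCc3ccccc3)c(OCc3ccccc3)c1)[C@H](OCc3ccccc3)C2 | intermediate
14 | octa-O-benzyl-epiguibourtinidol-(4β→8)-epicatechin, (2R,3R,4R)-3,7-bis(benzyloxy)-2-[4-(benzyloxy)phenyl]-4-[(2R,3R)-3,5,7-tris(benzyloxy)-2-[3,4-bis(benzyloxy)phenyl]chroman-8-yl]chromane | c5ccccc5COc1ccc([C@H]2Oc3cc(OCc5ccccc5)ccc3[C@H](c3c(OCc5ccccc5)cc(OCc5ccccc5)c4c3O[C@H](c3ccc(OCc5ccccc5)c(OCc5ccccc5)c3)[C@H](OCc5ccccc5)C4)[C@H]2OCc5ccccc5)cc1 | intermediate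
15 | epiguibourtinidol-(4β→8)-epicatechin, (2R,3R,4R)-2-(4-hydroxyphenyl)-4-[(2R,3R)-2-(3,4-dihydroxyphenyl)-3,5,7-trihydroxychroman-8-yl]chromane-3,7-diol | Oc1ccc([C@H]2Oc3cc(O)ccc3[C@H](c3c(O)cc(O)c4c3O[C@H](c3ccc(O)c(O)c3)[C@H](O)C4)[C@H]2O)cc1 | target

**Step count and risks**

Total steps: 10. Longest linear sequence: 7 steps (steps 1, 2, 3, 4, 8, 9, 10).

Steps most likely to fail:

1. Step 9. The cation may lose the C-3 proton to give an enol ether, the C-2 benzylic aryl ether may ionise with loss of the phenol, or the facial bias at C-4 may be insufficient. The fallback reverses the polarity and closes the ring before the interflavan bond is made; it sets out from aldehyde 7 and penta-O-benzylepicatechin 10 and returns at 14. Aldehyde 7 is cyclised by intramolecular Friedel–Crafts hydroxyalkylation (SnCl4, CH2Cl2, −78 °C, cold quench) through the carbon para to the benzyloxy group to give (2R,3R)-3,7-bis(benzyloxy)-2-[4-(benzyloxy)phenyl]chroman-4-ol F1 as a mixture of C-4 epimers. Its C-4 hydroxyl is then ionised with Me3SiOTf at −78 °C in the presence of excess 10. Attack of C-8 of 10 on the cyclic benzylic cation anti to the pseudoaxial 3-benzyloxy group, the usual outcome for 2,3-cis flavan C-4 cations, should give 14. The upper pyran ring remains the last ring closed.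

2. Step 3. Transmetalation to the hindered secondary copper alkoxide may be slow, so that protodeboronation of 5, aryl homocoupling or oxidation of the benzylic alcohol back to 3 takes over. The fallback forms the aryl ether with an aryne; it sets out from 4 and returns at 6. Commercial 3-(benzyloxy)phenol is treated with isopropyl isocyanate and Et3N to give 3-(benzyloxy)phenyl N-isopropylcarbamate F2. Directed ortho-lithiation between the two oxygens (Me3CMe2SiOTf, TMEDA; n-BuLi, −78 °C; Me3SiCl) gives 3-(benzyloxy)-2-(trimethylsilyl)phenyl N-isopropylcarbamate F3. One-pot carbamate cleavage and triflation (DBU, Et2NH; then PhNTf2) gives 3-(benzyloxy)-2-(trimethylsilyl)phenyl trifluoromethanesulfonate F4. CsF in MeCN (or KF/18-crown-6 in THF) at or below rt releases 3-(benzyloxy)benzyne F5 in the presence of 4. The benzyloxy group beside the triple bond distorts the aryne so that the alcohol oxygen adds to the distal carbon, placing the developing negative charge next to the inductively withdrawing oxygen; protonation should then give 6 as the only regioisomer, with the carbinol configuration untouched.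

3. Step 8. The hindered, basic aryllithium may enolise the α-alkoxy aldehyde, with epimerisation at the α-carbon or β-elimination of the aryloxide, instead of adding to it. The fallback replaces the aldehyde addition by acylation and reduction; it sets out from ester 6 and bromide 11 (via 12) and returns at 13. Aryllithium 12 is acylated by 6 in THF at −78 °C to give (2S,3R)-2-(benzyloxy)-3-[3-(benzyloxy)phenoxy]-3-[4-(benzyloxy)phenyl]-1-[(2R,3R)-3,5,7-tris(benzyloxy)-2-[3,4-bis(benzyloxy)phenyl]chroman-8-yl]propan-1-one F6, a di-ortho-substituted aryl ketone that should resist a second addition. NaBH4 in THF/MeOH at 0 °C then reduces F6 to 13, again as an epimer mixture that step 9 makes irrelevant.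

**Further compounds**

F1 | step 9 | (2R,3R)-3,7-bis(benzyloxy)-2-[4-(benzyloxy)phenyl]chroman-4-ol (C-4 epimers) | c5ccccc5COc1ccc([C@H]2Oc3cc(OCc5ccccc5)ccc3C(O)[C@H]2OCc5ccccc5)cc1
F2 | step 3 | 3-(benzyloxy)phenyl N-isopropylcarbamate | CC(C)NC(=O)Oc1cccc(OCc2ccccc2)c1
F3 | step 3 | 3-(benzyloxy)-2-(trimethylsilyl)phenyl N-isopropylcarbamate | CC(C)NC(=O)Oc1cccc(OCc2ccccc2)c1[Si](C)(C)C
F4 | step 3 | 3-(benzyloxy)-2-(trimethylsilyl)phenyl trifluoromethanesulfonate | C[Si](C)(C)c1c(OCc2ccccc2)cccc1OS(=O)(=O)C(F)(F)F
F5 | step 3 | 3-(benzyloxy)benzyne (3-(benzyloxy)-1,2-didehydrobenzene, not isolated) | C1(OCc2ccccc2)=CC=CC#C1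
F6 | step 8 | (2S,3R)-2-(benzyloxy)-3-[3-(benzyloxy)phenoxy]-3-[4-(benzyloxy)phenyl]-1-[(2R,3R)-3,5,7-tris(benzyloxy)-2-[3,4-bis(benzyloxy)phenyl]chroman-8-yl]propan-1-one | c1ccccc1COc1ccc(cc1)[C@@H](Oc1cccc(OCc2ccccc2)c1)[C@H](OCc1ccccc1)C(=O)c1c(OCc3ccccc3)cc(OCc3ccccc3)c2c1O[C@H](c1ccc(OCc3ccccc3)c(OCc3ccccc3)c1)[C@H](OCc3ccccc3)C2
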